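**Retrosynthetic overview**

1. Feature: the ring A carbon that carries the diaryl ether oxygen (C2, between carboxyl carbon C1 and hydroxyl carbon C3) is built as the quaternary C2 of a benzofuran-3(2H)-one fused to ring B. The furanone ketone carbon is the ring B carboxyl in masked form, and ring A C3 (OH) and C5 (OMe) are the carbonyls of a cyclohexane-1,3-dione flanking the chlorine carbon C4.
2. Target 14 ⇒ diacid 13 (O-demethylation ortho to the ring B carboxyl) ⇒ spiro dienone 11, by retro-Claisen cleavage of the bond between the furanone ketone carbon and the spiro carbon; this aromatises ring A and releases the ring B carboxyl.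
3. 11 ⇒ spiro trione 8 by C5'–C6' dehydrogenation, O-methylation of the distal enol and chlorination at C3'.
4. 8 ⇒ benzofuranone β-keto ester 5 + methyl (E)-4-oxopent-2-enoate 6 by Michael–Claisen spiroannulation (ring A bonds C1–C2 and C3–C4).
5. 5 ⇒ diester 4 ⇒ phenol 2 ⇒ methyl 2,6-dihydroxy-4-methylbenzoate 1. Ring order: ring B is bought, the furanone ring is closed in step 3, ring A in step 4, and the furanone ring is opened again in step 8.

Key step: step 4

Remark: the target has no stereocentre, so the spiro intermediates are carried as racemates (diastereomer mixtures where two centres exist). Primed locants refer to the spiro ring: C1' = ring A C2, C2' = C3, C3' = C4, C4' = C5, C5' = C6, C6' = C1.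

**Route**

Step 1
Reactants: 1 methyl 2,6-dihydroxy-4-methylbenzoate
Product: 2 methyl 2-hydroxy-6-methoxy-4-methylbenzoate
Conditions: CH3I (1.05 equiv), K2CO3 (1.1 equiv), acetone, reflux
Reagents that add atoms: iodomethane, CI
Why: Williamson O-methylation of two equivalent phenols; after the first alkylation the remaining OH is held in a hydrogen bond to the ester carbonyl, so the monoether should predominate and the diether is removed by chromatography.

Step 2
Reactants: 2 methyl 2-hydroxy-6-methoxy-4-methylbenzoate; 3 methyl bromoacetate
Product: 4 methyl 2-methoxy-6-(2-methoxy-2-oxoethoxy)-4-methylbenzoate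
Conditions: K2CO3 (1.5 equiv), DMF, 60 °C
Reagents that add atoms: methyl bromoacetate (compound 3), COC(=O)CBr
Why: Williamson alkylation (SN2) of the remaining phenoxide with a reactive α-bromo ester in a polar aprotic solvent, which should leave both esters untouched.

Step 3
Reactants: 4 methyl 2-methoxy-6-(2-methoxy-2-oxoethoxy)-4-methylbenzoate
Product: 5 methyl 4-methoxy-6-methyl-3-oxo-2,3-dihydrobenzofuran-2-carboxylate (racemic keto form, expected mainly as its 3-hydroxybenzofuran enol)
Conditions: NaOCH3 (1.5 equiv), CH3OH, reflux; then aq. HCl
Reagents that add atoms: none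
Why: Dieckmann condensation, in which the aryloxyacetate enolate attacks the ortho aryl ester (5-exo-trig) and deprotonation of the aromatic enol product pulls the equilibrium over; methoxide matches both esters and the C2 centre of the keto form is racemic and enolisable.

Step 4
Reactants: 5 methyl 4-methoxy-6-methyl-3-oxo-2,3-dihydrobenzofuran-2-carboxylate; 6 methyl (E)-4-oxopent-2-enoate
Product: 8 methyl 4-methoxy-6-methyl-2',3,4'-trioxo-3H-spiro[benzofuran-2,1'-cyclohexane]-6'-carboxylate (racemic mixture of diastereomers), via Michael adduct keto diester 7 (not isolated)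
Conditions: 6 (1.05 equiv), KOC(CH3)3 (0.1 equiv), THF, 0 °C to rt; then KOC(CH3)3 (1.3 equiv), THF, 0 to 40 °C; then aq. HCl
Reagents that add atoms: methyl (E)-4-oxopent-2-enoate (compound 6), CC(=O)/C=C/C(=O)OC
Why: The potassium enolate of 5 (a soft, C2-nucleophilic 3-oxidobenzofuran) adds to 6 at the alkene carbon β to the ketone, the stronger acceptor, giving keto diester 7 with the quaternary ether carbon in place; with a full equivalent of KOC(CH3)3 the methyl ketone is enolised reversibly and its terminal carbon acylates on the neighbouring C2 ester with loss of methoxide. This is the Michael–Claisen (dimedone-type) annulation by which benzofuran-3(2H)-one-2-carboxylates and enones are converted into grisan-3,2',4'-triones. Ring A closes by a 6-(enolendo)-exo-trig acyl substitution, whereas closure through the internal methylene would need a four-membered ring and closure on the side-chain ester a disfavoured 5-(enolendo)-exo-trig path. The two new stereocentres, spiro C1' and C6', are under no control beyond equilibration of the epimerisable C6' ester position, and none is needed because both are erased when ring A is aromatised. The selectivities needed are the site of conjugate addition, secured by the ketone outranking the ester as activating group, and Claisen closure over Robinson-type aldol at C3, secured by the poor electrophilicity of the C3 aryl ketone (conjugated with two ortho oxygens and flanked by the 4-methoxy group) and by irreversible deprotonation of the 1,3-dione, which also leaves too little free alkoxide for retro-Dieckmann cleavage.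

Step 5
Reactants: 8 methyl 4-methoxy-6-methyl-2',3,4'-trioxo-3H-spiro[benzofuran-2,1'-cyclohexane]-6'-carboxylate
Product: 9 methyl 3'-chloro-4'-hydroxy-4-methoxy-6-methyl-2',3-dioxo-3H-spiro[benzofuran-2,1'-cyclohex[3]ene]-6'-carboxylate (enol form of the 3'-chloro trione; racemic mixture of diastereomers)
Conditions: N-chlorosuccinimide (1.0 equiv), CH2Cl2, 0 °C
Reagents that add atoms: N-chlorosuccinimide, O=C1CCC(=O)N1Cl
Why: Electrophilic α-chlorination of a 1,3-dicarbonyl compound; the enol of the cyclohexane-1,3-dione is by far the most nucleophilic site, so one equivalent of reagent at 0 °C should chlorinate C3' only and leave the less activated ring B alone.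

Step 6
Reactants: 9 methyl 3'-chloro-4'-hydroxy-4-methoxy-6-methyl-2',3-dioxo-3H-spiro[benzofuran-2,1'-cyclohex[3]ene]-6'-carboxylate
Product: 10 methyl 3'-chloro-4,4'-dimethoxy-6-methyl-2',3-dioxo-3H-spiro[benzofuran-2,1'-cyclohex[3]ene]-6'-carboxylate (racemic mixture of diastereomers)
Conditions: HC(OCH3)3 (5 equiv), CH3OH, p-toluenesulfonic acid (cat.), 50 °C
Reagents that add atoms: methanol, CO; trimethyl orthoformate, COC(OC)OC
Why: Acid-catalysed enol ether formation of a cyclic 1,3-dione (a vinylogous Fischer esterification) under equilibrating conditions; methanol should add to the C4' carbonyl, which has a CH2 neighbour, in preference to the C2' carbonyl, which is neopentyl-like beside the fully substituted spiro carbon, so the distal 4'-methyl enol ether should dominate while the orthoformate removes water.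

Step 7
Reactants: 10 methyl 3'-chloro-4,4'-dimethoxy-6-methyl-2',3-dioxo-3H-spiro[benzofuran-2,1'-cyclohex[3]ene]-6'-carboxylate
Product: 11 methyl 3'-chloro-4,4'-dimethoxy-6-methyl-2',3-dioxo-3H-spiro[benzofuran-2,1'-cyclohexa[3,5]diene]-6'-carboxylate (racemic)
Conditions: 2,3-dichloro-5,6-dicyano-1,4-benzoquinone (DDQ, 1.5 equiv), camphorsulfonic acid (cat.), 1,4-dioxane, 90 °C; crude product taken on without delay
Reagents that add atoms: none
Why: Quinone dehydrogenation of an enone at its γ,δ-positions, as in the conversion of cyclohex-2-enones into linear dienones with DDQ or chloranil under acid catalysis; acid forms the 2'-hydroxy-2',4'-dienol through the only enolisable position C5', DDQ abstracts hydride from C6' to give a cation stabilised by the 4'-methoxy and 2'-hydroxy groups, and proton loss gives the conjugated dienone ester, which removes the C6' stereocentre.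

Step 8
Reactants: 11 methyl 3'-chloro-4,4'-dimethoxy-6-methyl-2',3-dioxo-3H-spiro[benzofuran-2,1'-cyclohexa[3,5]diene]-6'-carboxylate
Product: 13 4-chloro-2-(2-carboxy-3-methoxy-5-methylphenoxy)-3-hydroxy-5-methoxybenzoic acid, via ring-opened monoester acid 12 (not isolated)
Conditions: NaOH (2 M aq., 5 equiv), THF, 0 to 50 °C; then aq. HCl to pH 1
Reagents that add atoms: sodium hydroxide, [Na+].[OH-]; water, O
Why: Retro-Claisen cleavage of a non-enolisable 1,3-diketone; hydroxide adds to the strained furanone ketone C3 and the C3–spiro bond breaks because the departing carbon becomes part of an aromatic phenoxide (the aromatisation-driven opening by which grisadienones give diaryl ether acids), after which the unhindered ring A methyl ester is saponified and the last stereocentre is gone.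

Step 9
Reactants: 13 4-chloro-2-(2-carboxy-3-methoxy-5-methylphenoxy)-3-hydroxy-5-methoxybenzoic acid
Product: 14 2-(2-carboxy-3-hydroxy-5-methylphenoxy)-4-chloro-3-hydroxy-5-methoxybenzoic acid (target)
Conditions: BCl3 (1 M in CH2Cl2, 6 equiv), CH2Cl2, −78 to 0 °C; then H2O
Reagents that add atoms: none
Why: Chelation-controlled aryl methyl ether cleavage with BCl3; boron bound to the ring B carboxyl coordinates the ortho methoxy oxygen in a six-membered chelate and chloride removes the methyl by SN2, whereas the ring A methoxy group has no ortho carbonyl (it lies between Cl and H) and the diaryl ether is inert at this temperature.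

**Compound list**

1 | methyl 2,6-dihydroxy-4-methylbenzoate | COC(=O)c1c(O)cc(C)cc1O | starting material
2 | methyl 2-hydroxy-6-methoxy-4-methylbenzoate | COC(=O)c1c(O)cc(C)cc1OC | intermediate
3 | methyl bromoacetate | COC(=O)CBr | starting material
4 | methyl 2-methoxy-6-(2-methoxy-2-oxoethoxy)-4-methylbenzoate | COC(=O)COc1cc(C)cc(OC)c1C(=O)OC | intermediate
5 | methyl 4-methoxy-6-methyl-3-oxo-2,3-dihydrobenzofuran-2-carboxylate (racemic; enolises to the 3-hydroxybenzofuran) | COC(=O)C1Oc2cc(C)cc(OC)c2C1=O | intermediate
6 | methyl (E)-4-oxopent-2-enoate | CC(=O)/C=C/C(=O)OC | starting material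
7 | methyl 4-methoxy-2-(1-methoxy-1,4-dioxopentan-2-yl)-6-methyl-3-oxo-2,3-dihydrobenzofuran-2-carboxylate (Michael adduct, racemic diastereomer mixture, not isolated) | COC(=O)C(CC(C)=O)C1(C(=O)OC)Oc2cc(C)cc(OC)c2C1=O | intermediate
8 | methyl 4-methoxy-6-methyl-2',3,4'-trioxo-3H-spiro[benzofuran-2,1'-cyclohexane]-6'-carboxylate (racemic diastereomer mixture) | COC(=O)C1CC(=O)CC(=O)C12Oc1cc(C)cc(OC)c1C2=O | intermediate
9 | methyl 3'-chloro-4'-hydroxy-4-methoxy-6-methyl-2',3-dioxo-3H-spiro[benzofuran-2,1'-cyclohex[3]ene]-6'-carboxylate (racemic diastereomer mixture, enol tautomer) | COC(=O)C1CC(O)=C(Cl)C(=O)C12Oc1cc(C)cc(OC)c1C2=O | intermediate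
10 | methyl 3'-chloro-4,4'-dimethoxy-6-methyl-2',3-dioxo-3H-spiro[benzofuran-2,1'-cyclohex[3]ene]-6'-carboxylate (racemic diastereomer mixture) | COC(=O)C1CC(OC)=C(Cl)C(=O)C12Oc1cc(C)cc(OC)c1C2=O | intermediate
11 | methyl 3'-chloro-4,4'-dimethoxy-6-methyl-2',3-dioxo-3H-spiro[benzofuran-2,1'-cyclohexa[3,5]diene]-6'-carboxylate (racemic) | COC(=O)C1=CC(OC)=C(Cl)C(=O)C12Oc1cc(C)cc(OC)c1C2=O | intermediate
12 | 2-[3-chloro-2-hydroxy-4-methoxy-6-(methoxycarbonyl)phenoxy]-6-methoxy-4-methylbenzoic acid (not isolated) | COC(=O)c1cc(OC)c(Cl)c(O)c1Oc1cc(C)cc(OC)c1C(=O)O | intermediate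
13 | 4-chloro-2-(2-carboxy-3-methoxy-5-methylphenoxy)-3-hydroxy-5-methoxybenzoic acid | COc1cc(C(=O)O)c(Oc2cc(C)cc(OC)c2C(=O)O)c(O)c1Cl | intermediate
14 | 2-(2-carboxy-3-hydroxy-5-methylphenoxy)-4-chloro-3-hydroxy-5-methoxybenzoic acid | COc1cc(C(=O)O)c(Oc2cc(C)cc(O)c2C(=O)O)c(O)c1Cl | target

**Step count**

Total steps: 9. Longest linear sequence: 9 steps (1 to 14).

**Steps most likely to fail**

Step 7 (dehydrogenation). Hydride transfer from C6'–H, which is α to an ester and beside the quaternary spiro carbon, may be slow, so that acid-induced loss of the enol ether methyl group or unselective oxidation competes on prolonged heating. The fallback sets out from 10 and comes back at 11. Radical allylic bromination at C5' (N-bromosuccinimide, azobisisobutyronitrile cat., PhCF3, 80 °C; Wohl–Ziegler conditions as used for γ-bromination of β-alkoxy enones) should give methyl 5'-bromo-3'-chloro-4,4'-dimethoxy-6-methyl-2',3-dioxo-3H-spiro[benzofuran-2,1'-cyclohex[3]ene]-6'-carboxylate F1. Triethylamine in CH2Cl2 at 0 °C should then remove HBr across C5'–C6', the C6' proton being α to the ester, to give 11. The C5' radical is allylic and flanked by the methoxy-substituted enone, so it should form in preference to the ring B benzylic radical.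

Step 6 (regiochemistry of enol ether formation). Once the chlorine is in place, methanol addition at the hindered C2' carbonyl may not be disfavoured enough, giving much of the 2'-methoxy isomer, or etherification may stall because the chlorine lowers the basicity of both carbonyls. The fallback sets out from 8 and comes back at 10, with the order of the two operations reversed. The unchlorinated trione 8 is etherified first (HC(OCH3)3, CH3OH, p-toluenesulfonic acid cat., 50 °C), where the preference for the carbonyl remote from a quaternary centre is established for 4,4-disubstituted cyclohexane-1,3-diones. This should give methyl 4,4'-dimethoxy-6-methyl-2',3-dioxo-3H-spiro[benzofuran-2,1'-cyclohex[3]ene]-6'-carboxylate F2. N-Chlorosuccinimide (1.0 equiv, CH2Cl2, 0 °C) should then chlorinate the nucleophilic α-carbon C3' of the β-methoxy enone to give 10.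

Step 4 (key step). Under the full equivalent of base the Michael adduct may fragment by retro-Michael loss of the stabilised benzofuranolate, or may close by aldol at C3, faster than the methyl ketone enolate is acylated. The fallback sets out from 5 and comes back at 8, and builds ring A by cycloaddition instead.
- Hydrolysis and decarboxylation of 5 (aq. HCl, acetic acid, reflux) should give 4-methoxy-6-methylbenzofuran-3(2H)-one F3.
- Aldol condensation with methyl glyoxylate (neutral Al2O3, CH2Cl2, rt, as in aurone synthesis) should give methyl (Z)-2-(4-methoxy-6-methyl-3-oxobenzofuran-2(3H)-ylidene)acetate F4; either alkene isomer would serve.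
- Diels–Alder reaction of this 2-alkylidene benzofuranone with 1-methoxy-1,3-bis(trimethylsilyloxy)buta-1,3-diene (toluene, 110 °C) should give the cycloadduct methyl 2',4-dimethoxy-6-methyl-3-oxo-2',4'-bis(trimethylsilyloxy)-3H-spiro[benzofuran-2,1'-cyclohex[3]ene]-6'-carboxylate F5. The nucleophilic CH2 terminus of the diene should bond to the exocyclic carbon β to the furanone ketone and the ketene acetal carbon to C2.
- F5 is not isolated; aqueous HCl in THF should hydrolyse it to 8.

**Further compounds**

F1 | step 7 | methyl 5'-bromo-3'-chloro-4,4'-dimethoxy-6-methyl-2',3-dioxo-3H-spiro[benzofuran-2,1'-cyclohex[3]ene]-6'-carboxylate | COC(=O)C1C(Br)C(OC)=C(Cl)C(=O)C12Oc1cc(C)cc(OC)c1C2=O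
F2 | step 6 | methyl 4,4'-dimethoxy-6-methyl-2',3-dioxo-3H-spiro[benzofuran-2,1'-cyclohex[3]ene]-6'-carboxylate | COC(=O)C1CC(OC)=CC(=O)C12Oc1cc(C)cc(OC)c1C2=O
F3 | step 4 | 4-methoxy-6-methylbenzofuran-3(2H)-one | COc1cc(C)cc2OCC(=O)c12
F4 | step 4 | methyl (Z)-2-(4-methoxy-6-methyl-3-oxobenzofuran-2(3H)-ylidene)acetate | COC(=O)/C=C1\Oc2cc(C)cc(OC)c2C1=O
F5 | step 4 | methyl 2',4-dimethoxy-6-methyl-3-oxo-2',4'-bis(trimethylsilyloxy)-3H-spiro[benzofuran-2,1'-cyclohex[3]ene]-6'-carboxylate | COC(=O)C1CC(O[Si](C)(C)C)=CC(OC)(O[Si](C)(C)C)C12Oc1cc(C)cc(OC)c1C2=O
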